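## Retrosynthetic overview

1. The target comes from its undeca-O-benzyl ether by one hydrogenolysis.
2. The trimer is cut at both C-4→C-8 bonds. The chain grows from the catechin starter unit upward: epicatechin C-4 cation + benzylated catechin gives the dimer, then the epiafzelechin C-4 cation + dimer gives the trimer. Each new bond forms trans to the 3-OH (4β).
3. Both cations come from DDQ oxidation at C-4 of the benzylated 2,3-cis flavan-3-ols (the quinone-methide stage), stored as 2-ethoxyethyl ethers.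
4. (−)-Epiafzelechin comes from pelargonidin chloride by hydride transfer, tautomerisation and a second hydride transfer, as anthocyanidin reductase is thought to work. This sets C-2 and C-3 (cis, 2R,3R) in one step.
5. Rings: only ring C of the top unit is built, by O-1–C-2 closure of an enone made from 2,4,6-trihydroxybenzaldehyde and 2-hydroxy-1-(4-hydroxyphenyl)ethanone. Rings C of the middle and bottom units come intact with (−)-epicatechin and (+)-catechin.

Assumption: in step 6 the (R,R)-TsDPEN catalyst is taken to deliver hydride to the Si face of C-3 (giving 3R); if a first run gives the antipode, the (S,S) catalyst is used and nothing else changes.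

## Route

Step 1
Reactants: 1 (+)-catechin
Product: 2 5,7,3',4'-tetra-O-benzyl-(+)-catechin
Conditions: BnBr (4.4 equiv), K2CO3 (5 equiv), DMF, 0 °C → rt, 16 h
Reagents that add atoms: benzyl bromide, BrCc1ccccc1
Why: Williamson etherification in which K2CO3 deprotonates only the four phenols, so the secondary 3-OH stays free and neither stereocentre is touched.

Step 2
Reactants: 3 (−)-epicatechin
Product: 4 5,7,3',4'-tetra-O-benzyl-(−)-epicatechin
Conditions: BnBr (4.4 equiv), K2CO3 (5 equiv), DMF, 0 °C → rt, 16 h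
Reagents that add atoms: benzyl bromide, BrCc1ccccc1
Why: Williamson etherification of the four phenols only, run cold so that the 2,3-cis stereocentres are not epimerised.

Step 3
Reactants: 4 5,7,3',4'-tetra-O-benzyl-(−)-epicatechin
Product: 5 4β-(2-ethoxyethoxy)-5,7,3',4'-tetra-O-benzylepicatechin (2R,3R,4S; 2,3-cis-3,4-trans)
Conditions: DDQ (2 equiv), 2-ethoxyethanol (5 equiv), CH2Cl2, rt, 2 h
Reagents that add atoms: 2-ethoxyethanol, CCOCCO
Why: DDQ benzylic oxidation in which hydride abstraction from C-4 gives the quinone-methide-type cation stabilised by the ring A oxygens, and the alcohol adds anti to the neighbouring 3-OH, which sets C-4 as 4β.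

Step 4
Reactants: 5 4β-(2-ethoxyethoxy)-5,7,3',4'-tetra-O-benzylepicatechin; 2 5,7,3',4'-tetra-O-benzyl-(+)-catechin
Product: 6 octa-O-benzylprocyanidin B1 [5,7,3',4'-tetra-O-benzylepicatechin-(4β→8)-5,7,3',4'-tetra-O-benzylcatechin]
Conditions: 2 (4 equiv), Me3SiOSO2CF3 (0.5 equiv), CH2Cl2, −78 °C, 10 min; aq. NaHCO3 quench
Reagents that add atoms: none
Why: Lewis-acid-promoted Friedel–Crafts alkylation in which ionisation of the 4-ether regenerates the C-4 cation (the extension unit), the excess starter unit traps it through its most nucleophilic carbon C-8, and attack anti to the 3-OH gives only the 4β→8 (3,4-trans) bond.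

Step 5
Reactants: 7 2,4,6-trihydroxybenzaldehyde; 8 2-hydroxy-1-(4-hydroxyphenyl)ethan-1-one
Product: 10 pelargonidin chloride, via 2-hydroxychalcone 9 (not isolated)
Conditions: HCl (gas), EtOAc/MeOH, 0 °C → rt, 24 h; salt filtered off
Reagents that add atoms: hydrogen chloride, Cl
Why: Robinson anthocyanidin synthesis in which acid-catalysed aldol condensation gives enone 9, whose ortho-phenol closes ring C through the O-1–C-2 bond and loss of water aromatises it to the flavylium salt, which has no stereocentre.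

Step 6
Reactants: 10 pelargonidin chloride
Product: 13 (−)-epiafzelechin, via flav-2-en-3-ol 11 (not isolated), via flavan-3-one 12 (not isolated)
Conditions: RuCl[(R,R)-TsDPEN](p-cymene) (3 mol %), HCO2H/Et3N (5:2), DMF, 40 °C, Ar
Reagents that add atoms: none
Why: Proposed new method: the flavylium cation is a strong hydride acceptor, so the ruthenium hydride formed from formate adds H− at C-4 to give enol 11, which tautomerises to ketone 12 whose C-2 (benzylic, α-oxy, α-keto) epimerises through 11 faster than the ketone is reduced, and the catalyst then reduces only the (2R)-ketone on the Si face of C-3 anti to ring B, giving the 2,3-cis (2R,3R) alcohol by dynamic kinetic resolution in the hydride–tautomerise–hydride order proposed for anthocyanidin reductase; the closest known reactions are Noyori–Ikariya transfer hydrogenation of racemising α-aryl cyclic ketones to cis-alcohols, formate transfer hydrogenation of iminium- and pyrylium-type cations, and the hydrogenation of cyanidin chloride over PtO2 to racemic epicatechin.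

Step 7
Reactants: 13 (−)-epiafzelechin
Product: 14 5,7,4'-tri-O-benzyl-(−)-epiafzelechin
Conditions: BnBr (3.3 equiv), K2CO3 (4 equiv), DMF, 0 °C → rt, 16 h
Reagents that add atoms: benzyl bromide, BrCc1ccccc1
Why: Williamson etherification of the three phenols only, with the 4'-OH capped early in the cold so that base-induced opening of ring C through a ring B quinone methide (C-2 epimerisation) does not compete.

Step 8
Reactants: 14 5,7,4'-tri-O-benzyl-(−)-epiafzelechin
Product: 15 4β-(2-ethoxyethoxy)-5,7,4'-tri-O-benzylepiafzelechin (2R,3R,4S; 2,3-cis-3,4-trans)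
Conditions: DDQ (2 equiv), 2-ethoxyethanol (5 equiv), CH2Cl2, rt, 2 h
Reagents that add atoms: 2-ethoxyethanol, CCOCCO
Why: The same DDQ benzylic oxidation as in step 3, which depends only on the dialkoxylated ring A, with the alcohol again adding anti to the 3-OH to give the 4β ether.

Step 9
Reactants: 15 4β-(2-ethoxyethoxy)-5,7,4'-tri-O-benzylepiafzelechin; 6 octa-O-benzylprocyanidin B1
Product: 16 undeca-O-benzyl trimer [5,7,4'-tri-O-benzylepiafzelechin-(4β→8)-5,7,3',4'-tetra-O-benzylepicatechin-(4β→8)-5,7,3',4'-tetra-O-benzylcatechin]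
Conditions: 6 (1.5 equiv), AgOSO2CF3 (1 equiv), CH2Cl2, 0 °C → rt
Reagents that add atoms: none
Why: Silver-triflate-promoted Friedel–Crafts alkylation in which the C-4 cation from 15 is taken up by the only free C-8 of 6 (on its upper unit, more reactive and less hindered than either C-6) from the face anti to the 3-OH, so the second 4β→8 bond forms with 3,4-trans geometry.

Step 10
Reactants: 16 undeca-O-benzyl trimer
Product: 17 epiafzelechin-(4β→8)-epicatechin-(4β→8)-catechin (CNP0158921.1, the target)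
Conditions: H2 (1 atm), Pd(OH)2/C, THF/MeOH/H2O (20:1:1), rt
Reagents that add atoms: none
Why: Catalytic hydrogenolysis cleaves the eleven benzyl ethers under neutral conditions and leaves the interflavan C–C bonds, the three 3-OH groups and all eight stereocentres untouched.

## Compound list

1 | (+)-catechin, (2R,3S)-2-(3,4-dihydroxyphenyl)chroman-3,5,7-triol | Oc1cc(O)c2c(c1)O[C@H](c1ccc(O)c(O)c1)[C@@H](O)C2 | starting material
2 | 5,7,3',4'-tetra-O-benzyl-(+)-catechin (2R,3S) | c1ccccc1COc1cc(OCc3ccccc3)c2c(c1)O[C@H](c1ccc(OCc3ccccc3)c(OCc3ccccc3)c1)[C@@H](O)C2 | intermediate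
3 | (−)-epicatechin, (2R,3R)-2-(3,4-dihydroxyphenyl)chroman-3,5,7-triol | Oc1cc(O)c2c(c1)O[C@H](c1ccc(O)c(O)c1)[C@H](O)C2 | starting material
4 | 5,7,3',4'-tetra-O-benzyl-(−)-epicatechin (2R,3R) | c1ccccc1COc1cc(OCc3ccccc3)c2c(c1)O[C@H](c1ccc(OCc3ccccc3)c(OCc3ccccc3)c1)[C@H](O)C2 | intermediate
5 | 4β-(2-ethoxyethoxy)-5,7,3',4'-tetra-O-benzylepicatechin (2R,3R,4S; 2-aryl α, 3-OH α, 4-OR β) | c1ccccc1COc1cc(OCc3ccccc3)c2c(c1)O[C@H](c1ccc(OCc3ccccc3)c(OCc3ccccc3)c1)[C@H](O)[C@H]2OCCOCC | intermediate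
6 | octa-O-benzylprocyanidin B1, tetra-O-benzylepicatechin-(4β→8)-tetra-O-benzylcatechin (upper unit 2R,3R,4R; lower unit 2R,3S) | c1ccccc1COc1cc(OCc3ccccc3)c2c(c1)O[C@H](c1ccc(OCc3ccccc3)c(OCc3ccccc3)c1)[C@H](O)[C@H]2c1c(OCc3ccccc3)cc(OCc3ccccc3)c2c1O[C@H](c1ccc(OCc3ccccc3)c(OCc3ccccc3)c1)[C@@H](O)C2 | intermediate
7 | 2,4,6-trihydroxybenzaldehyde | O=Cc1c(O)cc(O)cc1O | starting material
8 | 2-hydroxy-1-(4-hydroxyphenyl)ethan-1-one | O=C(CO)c1ccc(O)cc1 | starting material
9 | 2-hydroxy-1-(4-hydroxyphenyl)-3-(2,4,6-trihydroxyphenyl)prop-2-en-1-one (aryl and aroyl cis) | O=C(c1ccc(O)cc1)/C(O)=C\c1c(O)cc(O)cc1O | intermediate (not isolated)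
10 | pelargonidin chloride, 3,5,7-trihydroxy-2-(4-hydroxyphenyl)chromenylium chloride | Oc1ccc(cc1)-c1[o+]c2cc(O)cc(O)c2cc1O.[Cl-] | intermediate
11 | 2-(4-hydroxyphenyl)-4H-chromene-3,5,7-triol (flav-2-en-3-ol, achiral) | Oc1ccc(cc1)C1=C(O)Cc2c(O)cc(O)cc2O1 | intermediate (not isolated)
12 | 5,7-dihydroxy-2-(4-hydroxyphenyl)chroman-3-one (C-2 configurationally labile, both epimers in equilibrium) | O=C1Cc2c(O)cc(O)cc2OC1c1ccc(O)cc1 | intermediate (not isolated)
13 | (−)-epiafzelechin, (2R,3R)-2-(4-hydroxyphenyl)chroman-3,5,7-triol | Oc1cc(O)c2c(c1)O[C@H](c1ccc(O)cc1)[C@H](O)C2 | intermediate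
14 | 5,7,4'-tri-O-benzyl-(−)-epiafzelechin (2R,3R) | c1ccccc1COc1cc(OCc3ccccc3)c2c(c1)O[C@H](c1ccc(OCc3ccccc3)cc1)[C@H](O)C2 | intermediate
15 | 4β-(2-ethoxyethoxy)-5,7,4'-tri-O-benzylepiafzelechin (2R,3R,4S; 2-aryl α, 3-OH α, 4-OR β) | c1ccccc1COc1cc(OCc3ccccc3)c2c(c1)O[C@H](c1ccc(OCc3ccccc3)cc1)[C@H](O)[C@H]2OCCOCC | intermediate
16 | undeca-O-benzyl trimer, tri-O-benzylepiafzelechin-(4β→8)-tetra-O-benzylepicatechin-(4β→8)-tetra-O-benzylcatechin (all 2-aryl α; 3-OH α in top and middle units, β in bottom unit; both interflavan bonds β) | c5ccccc5COc1ccc([C@H]2Oc3cc(OCc5ccccc5)cc(OCc5ccccc5)c3[C@H](c3c(OCc5ccccc5)cc(OCc5ccccc5)c4c3O[C@H](c3ccc(OCc5ccccc5)c(OCc5ccccc5)c3)[C@H](O)[C@H]4c3c(OCc5ccccc5)cc(OCc5ccccc5)c4c3O[C@H](c3ccc(OCc5ccccc5)c(OCc5ccccc5)c3)[C@@H](O)C4)[C@H]2O)cc1 | intermediate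
17 | epiafzelechin-(4β→8)-epicatechin-(4β→8)-catechin, CNP0158921.1 | Oc1ccc([C@H]2Oc3cc(O)cc(O)c3[C@H](c3c(O)cc(O)c4c3O[C@H](c3ccc(O)c(O)c3)[C@H](O)[C@H]4c3c(O)cc(O)c4c3O[C@H](c3ccc(O)c(O)c3)[C@@H](O)C4)[C@H]2O)cc1 | target

## Step count and risks

Total steps: 10. Longest linear sequence: 6 (steps 5, 6, 7, 8, 9, 10).

Most likely to fail, in order:

Step 6 (reductase-like transfer hydrogenation of the flavylium salt). The unprotected ketone 12 may decompose before it is reduced, or the sense or level of induction may be poor. The fallback gives up asymmetric catalysis for a resolution; it sets out from 10 and comes back at 14. Hydrogenation of 10 over PtO2 (H2, 1 atm, EtOH) gives racemic epiafzelechin F1, cis by syn delivery of hydrogen. Benzylation as in step 7 gives racemic 5,7,4'-tri-O-benzylepiafzelechin F2. Esterification of its 3-OH with (S)-naproxen (DCC, 4-(dimethylamino)pyridine, CH2Cl2) gives two diastereomers, the (2R,3R) naproxen ester F3 and the (2S,3S) naproxen ester F4, which are separated on silica or by crystallisation. LiOH (THF/MeOH/H2O) on F3 gives enantiopure 14.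

Step 9 (coupling of electrophile 15 with the dimer 6). With a nucleophile that cannot be used in large excess, 15 can condense with itself through its own free C-8, and yields drop. The fallback blocks that position; it sets out from 14, uses 6, and comes back at 17. N-Bromosuccinimide (CH2Cl2, −78 °C → rt) brominates C-8 of 14 to give 8-bromo-5,7,4'-tri-O-benzylepiafzelechin F5. DDQ and 2-ethoxyethanol as in step 8 give 8-bromo-4β-(2-ethoxyethoxy)-5,7,4'-tri-O-benzylepiafzelechin F6, which can only act as an electrophile. Coupling with 6 (Me3SiOSO2CF3, CH2Cl2, −78 °C) gives the 8-bromo undeca-O-benzyl trimer F7. Hydrogenolysis (H2, Pd(OH)2/C, Et3N, THF/MeOH/H2O) removes the bromine together with the benzyl ethers and gives 17 directly.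

Step 5 (flavylium synthesis with a free α-ketol and an unprotected aldehyde). The free ketol 8 can self-condense or oxidise under HCl, and the salt may not crystallise cleanly. The fallback uses an acyl-protected aldol donor in a stepwise sequence; it sets out from 8, uses 7, and comes back at 10. Ac2O in pyridine converts 8 into 2-acetoxy-1-(4-acetoxyphenyl)ethan-1-one F8. Condensation of F8 with 7 (HCl gas, EtOAc, 0 °C) gives 3,4'-di-O-acetylpelargonidin chloride F9. HCl in MeOH then removes both acetates to give 10.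

## Further compounds

F1 | step 6 | racemic epiafzelechin (2R,3R and 2S,3S, 1:1) | Oc1cc(O)c2c(c1)O[C@H](c1ccc(O)cc1)[C@H](O)C2.Oc1cc(O)c2c(c1)O[C@@H](c1ccc(O)cc1)[C@@H](O)C2
F2 | step 6 | racemic 5,7,4'-tri-O-benzylepiafzelechin (2R,3R and 2S,3S, 1:1) | c1ccccc1COc1cc(OCc3ccccc3)c2c(c1)O[C@H](c1ccc(OCc3ccccc3)cc1)[C@H](O)C2.c1ccccc1COc1cc(OCc3ccccc3)c2c(c1)O[C@@H](c1ccc(OCc3ccccc3)cc1)[C@@H](O)C2
F3 | step 6 | (2R,3R)-5,7,4'-tri-O-benzylepiafzelechin 3-O-[(S)-2-(6-methoxynaphthalen-2-yl)propanoate] | c1ccccc1COc1cc(OCc3ccccc3)c2c(c1)O[C@H](c1ccc(OCc3ccccc3)cc1)[C@H](OC(=O)[C@@H](C)c1ccc3cc(OC)ccc3c1)C2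
F4 | step 6 | (2S,3S)-5,7,4'-tri-O-benzylepiafzelechin 3-O-[(S)-2-(6-methoxynaphthalen-2-yl)propanoate] | c1ccccc1COc1cc(OCc3ccccc3)c2c(c1)O[C@@H](c1ccc(OCc3ccccc3)cc1)[C@@H](OC(=O)[C@@H](C)c1ccc3cc(OC)ccc3c1)C2
F5 | step 9 | 8-bromo-5,7,4'-tri-O-benzylepiafzelechin (2R,3R) | c1ccccc1COc1cc(OCc3ccccc3)c2c(c1Br)O[C@H](c1ccc(OCc3ccccc3)cc1)[C@H](O)C2
F6 | step 9 | 8-bromo-4β-(2-ethoxyethoxy)-5,7,4'-tri-O-benzylepiafzelechin (2-aryl α, 3-OH α, 4-OR β) | c1ccccc1COc1cc(OCc3ccccc3)c2c(c1Br)O[C@H](c1ccc(OCc3ccccc3)cc1)[C@H](O)[C@H]2OCCOCC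
F7 | step 9 | 8-bromo undeca-O-benzyl trimer (bromine on C-8 of the top unit, otherwise as 16) | c5ccccc5COc1ccc([C@H]2Oc3c(Br)c(OCc5ccccc5)cc(OCc5ccccc5)c3[C@H](c3c(OCc5ccccc5)cc(OCc5ccccc5)c4c3O[C@H](c3ccc(OCc5ccccc5)c(OCc5ccccc5)c3)[C@H](O)[C@H]4c3c(OCc5ccccc5)cc(OCc5ccccc5)c4c3O[C@H](c3ccc(OCc5ccccc5)c(OCc5ccccc5)c3)[C@@H](O)C4)[C@H]2O)cc1
F8 | step 5 | 2-acetoxy-1-(4-acetoxyphenyl)ethan-1-one | CC(=O)OCC(=O)c1ccc(OC(C)=O)cc1
F9 | step 5 | 3,4'-di-O-acetylpelargonidin chloride | CC(=O)Oc1ccc(cc1)-c1[o+]c2cc(O)cc(O)c2cc1OC(C)=O.[Cl-]
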